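**Retrosynthetic overview**

- Feature: ring B is a fully substituted benzene whose three oxygen-bearing carbons alternate (C2' OH, C4' OH, C6' OMe). The methoxy carbon C6' lies between the methyl carbon C5' and the bridge carbon C1', and C3', between the two hydroxyls, carries the butanoyl group.
- Key disconnection: ring B is made last by a Danheiser benzannulation. A 2-benzyl-3-methoxy-4-methylcyclobutenone supplies C4', C5', C6' and C1' (with Me, OMe and the ring A CH2 already in place), and (triisopropylsilyloxy)acetylene supplies C2' and C3'; the bonds formed are C4'–C3' and C2'–C1'.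
- After the annulation: fluoride desilylation, Houben–Hoesch butanoylation at the one free ring B carbon (C3'), and hydrogenolysis of the three ring A benzyl ethers.
- Before it: the cyclobutenone comes from a [2+2] cycloaddition of methylketene with the ynol ether ArCH2–C≡C–OMe, itself made by coupling zinc methoxyacetylide (from trichloroethylene) with the ring A benzylic bromide.
- Ring order: ring A is bought (2-methylphloroglucinol; acylation, formylation, benzylation, reduction, bromination), then the four-membered ring, then ring B.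

Key step: step 10

Remark on the chemistry: the target has no stereocentre. Cyclobutenone 18 and the transient species 24 and 26 are racemic and lose their stereocentre on aromatisation. Ring B is numbered C1' (bridge carbon), C2' (OH), C3' (butanoyl), C4' (OH), C5' (Me), C6' (OMe).

**Route**

Step 1
Reactants: 1 2-methylphloroglucinol; 2 pentanoyl chloride
Product: 3 ketone 1-(2,4,6-trihydroxy-3-methylphenyl)pentan-1-one
Conditions: AlCl3, PhNO2, rt → 60 °C; aq HCl
Reagents that add atoms: none
Why: Friedel–Crafts C-acylation of the strongly activated phloroglucinol nucleus, whose two free ring carbons are equivalent, while the first acyl group deactivates the ring against a second acylation.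

Step 2
Reactants: 3 ketone 1-(2,4,6-trihydroxy-3-methylphenyl)pentan-1-one
Product: 5 aldehyde 2,4,6-trihydroxy-3-methyl-5-pentanoylbenzaldehyde, via aryl iminium chloride 4 (not isolated)
Conditions: POCl3, DMF, EtOAc, 0 °C → rt; then H2O, 50 °C
Reagents that add atoms: N,N-dimethylformamide (CN(C)C=O); water (O)
Why: Vilsmeier–Haack formylation at the single remaining ring C–H, which is ortho and para to three hydroxyls, followed by hydrolysis of the iminium salt; formylating before benzylation blocks the nucleophilic ring carbon that would otherwise be C-benzylated.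

Step 3
Reactants: 5 aldehyde 2,4,6-trihydroxy-3-methyl-5-pentanoylbenzaldehyde
Product: 6 tribenzyl ether 2,4,6-tris(benzyloxy)-3-methyl-5-pentanoylbenzaldehyde
Conditions: BnBr (excess), K2CO3, Bu4NI (catalytic), DMF, 60 °C
Reagents that add atoms: benzyl bromide (BrCc1ccccc1)
Why: Williamson etherification in a dipolar aprotic solvent favours O- over C-alkylation of the phenoxides, and warming with excess halide should also alkylate the chelated hydroxyls next to the two carbonyl groups.

Step 4
Reactants: 6 tribenzyl ether 2,4,6-tris(benzyloxy)-3-methyl-5-pentanoylbenzaldehyde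
Product: 7 benzylic alcohol 1-[2,4,6-tris(benzyloxy)-3-(hydroxymethyl)-5-methylphenyl]pentan-1-one
Conditions: NaBH4, THF–MeOH, −20 °C
Reagents that add atoms: none
Why: chemoselective borohydride reduction, the aldehyde reacting far faster than the aryl alkyl ketone, which is twisted out of plane and shielded by two ortho benzyloxy groups and its butyl chain.

Step 5
Reactants: 7 benzylic alcohol 1-[2,4,6-tris(benzyloxy)-3-(hydroxymethyl)-5-methylphenyl]pentan-1-one
Product: 8 benzylic bromide 1-[2,4,6-tris(benzyloxy)-3-(bromomethyl)-5-methylphenyl]pentan-1-one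
Conditions: CBr4, PPh3, CH2Cl2, 0 °C; used at once
Reagents that add atoms: carbon tetrabromide (BrC(Br)(Br)Br)
Why: Appel bromination converts the electron-rich benzylic alcohol to the bromide under neutral conditions, so no acid is present to ionise it, and the meta acyl group tempers the lability of the trialkoxybenzyl bromide.

Step 6
Reactants: 9 trichloroethylene
Product: 11 (E)-1,2-dichloro-1-methoxyethene, via dichloroacetylene 10 (not isolated)
Conditions: KH, MeOH, THF, 0 °C; then 9, −50 °C → rt; distillation
Reagents that add atoms: methanol (CO)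
Why: methoxide dehydrochlorinates trichloroethylene to dichloroacetylene, which stays in solution and takes up methanol by base-catalysed anti addition to give the (E)-dichlorovinyl ether (the classical alkoxide addition–elimination route to ynol ether precursors).

Step 7
Reactants: 11 (E)-1,2-dichloro-1-methoxyethene; 8 benzylic bromide 1-[2,4,6-tris(benzyloxy)-3-(bromomethyl)-5-methylphenyl]pentan-1-one
Product: 15 ynol ether 1-[2,4,6-tris(benzyloxy)-3-(3-methoxyprop-2-yn-1-yl)-5-methylphenyl]pentan-1-one, via chloro(methoxy)ethyne 12 (not isolated), via lithium methoxyacetylide 13 (not isolated), via bromo(methoxyethynyl)zinc 14 (not isolated)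
Conditions: 11 (1.3 equiv), n-BuLi (2 equiv per 11), THF, −78 → −40 °C; ZnBr2, −40 → 0 °C; then 8, PdCl2[(2-Ph2PC6H4)2O] (5 mol %), THF, rt; chromatography on Et3N-deactivated silica
Reagents that add atoms: none
Why: dehydrochlorination and chlorine–lithium exchange give lithium methoxyacetylide, which is transmetalated to zinc so that it neither adds to nor enolises the pentanoyl ketone of 8, and a Negishi-type palladium-catalysed sp–sp3 coupling with the benzylic bromide then forms the ArCH2–C≡C bond.

Step 8
Reactants: 15 ynol ether 1-[2,4,6-tris(benzyloxy)-3-(3-methoxyprop-2-yn-1-yl)-5-methylphenyl]pentan-1-one; 16 propanoyl chloride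
Product: 18 racemic 2-{[2,4,6-tris(benzyloxy)-3-methyl-5-pentanoylphenyl]methyl}-3-methoxy-4-methylcyclobut-2-en-1-one, via methylketene 17 (not isolated)
Conditions: Et3N, Et2O, slow addition of 16 (syringe pump), 0 °C → rt
Reagents that add atoms: none
Why: ketene–ynol ether [2+2] cycloaddition in which methylketene, released slowly by dehydrochlorination so that it does not dimerise, is attacked at its carbonyl carbon by the nucleophilic β-carbon of the ynol ether (the one bearing the benzylic CH2), which fixes the 2-benzyl-3-methoxy-4-methyl pattern; the stereocentre at C4 forms as the racemate and is lost later.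

Step 9
Reactants: 19 acetylene
Product: 22 (triisopropylsilyloxy)acetylene, via lithium acetylide 20 (not isolated), via lithium ethynolate 21 (not isolated)
Conditions: n-BuLi, THF, −78 °C (acetylene in excess); t-BuOOLi (from t-BuOOH, LiN(SiMe3)2), −78 → −20 °C; i-Pr3SiOSO2CF3, −78 → 0 °C; distillation
Reagents that add atoms: tert-butyl hydroperoxide, used as its lithium salt (CC(C)(C)OO); triisopropylsilyl trifluoromethanesulfonate (CC(C)[Si](C(C)C)(C(C)C)OS(=O)(=O)C(F)(F)F)
Why: electrophilic oxygen transfer from lithium tert-butyl peroxide to a lithium acetylide gives the ynolate (the established acetylide-oxygenation route to siloxyalkynes), and the hard, bulky silyl triflate should trap it at oxygen, the triisopropylsilyl group slowing isomerisation to the silylketene.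

Step 10
Reactants: 18 racemic 2-{[2,4,6-tris(benzyloxy)-3-methyl-5-pentanoylphenyl]methyl}-3-methoxy-4-methylcyclobut-2-en-1-one; 22 (triisopropylsilyloxy)acetylene
Product: 27 ring B phenol mono(triisopropylsilyl) ether 1-[2,4,6-tris(benzyloxy)-3-{[4-hydroxy-2-methoxy-3-methyl-6-(triisopropylsilyloxy)phenyl]methyl}-5-methylphenyl]pentan-1-one, via vinylketene 23 (not isolated), via 4-vinylcyclobutenone adduct 24 (not isolated), via dienylketene 25 (not isolated), via cyclohexa-2,4-dienone 26 (not isolated)
Conditions: 22 (2.5 equiv), toluene, 80 → 110 °C, sealed tube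
Reagents that add atoms: none
Why: Heating opens cyclobutenone 18 by four-electron electrocyclic cleavage of its C1–C4 bond (the 4-methyl group turning outward) to vinylketene 23, whose ketene C=C undergoes a regiospecific [2+2] cycloaddition with 22, the nucleophilic CH carbon of the alkyne bonding to the ketene carbonyl carbon and the siloxy carbon to the ketene α-carbon that carries the ring A benzyl group, to give 24. A second four-electron ring opening of 24 gives dienylketene 25, and ring B is closed by thermal disrotatory six-electron electrocyclisation between the ketene carbon and the methyl-bearing vinyl carbon, after which dienone 26 tautomerises to the phenol. This is the Danheiser benzannulation of a cyclobutenone with a heteroatom-substituted alkyne, whose siloxyalkyne variant is the established route to resorcinol monosilyl ethers. No stereocentre is created, since the stereocentres of 18, 24 and 26 are racemic and vanish on aromatisation. The selectivity needed is regiochemical and is secured by the polarisation of the O-silyl ynol ether, which places the unsubstituted carbon between the two oxygens and leaves the methoxy group, carried in from the cyclobutenone, between the methyl and bridge carbons; the alkyne is used in excess so that the vinylketene is taken up by it and not by the product phenol, and the fully substituted, benzyl-protected ring A offers nothing that reacts at this temperature.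

Step 11
Reactants: 27 ring B phenol mono(triisopropylsilyl) ether
Product: 28 ring B diol 1-[2,4,6-tris(benzyloxy)-3-[(4,6-dihydroxy-2-methoxy-3-methylphenyl)methyl]-5-methylphenyl]pentan-1-one
Conditions: Bu4NF, AcOH, THF, 0 °C
Reagents that add atoms: none
Why: fluoride cleaves the aryl silyl ether through formation of the strong Si–F bond, acetic acid buffers the phenoxide, and the benzyl ethers, the methyl ether and the ketone are untouched.

Step 12
Reactants: 28 ring B diol; 29 butanenitrile
Product: 31 ketone 1-[2,4,6-tris(benzyloxy)-3-[(3-butanoyl-2,4-dihydroxy-6-methoxy-5-methylphenyl)methyl]-5-methylphenyl]pentan-1-one, via ketiminium chloride 30 (not isolated)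
Conditions: ZnCl2 (catalytic), HCl (g), Et2O, 0 °C; then H2O, 60 °C
Reagents that add atoms: water (O)
Why: Houben–Hoesch acylation, in which the nitrilium electrophile attacks carbon C-selectively at the only free ring B position, flanked by two hydroxyls and para to the methoxy group (a phloroglucinol-type nucleus, the best substrate class for this reaction), at 0 °C and without the strong Lewis acids that would strip the benzyl ethers or cleave the diarylmethane bridge; mild aqueous hydrolysis of the ketiminium salt gives the ketone.

Step 13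
Reactants: 31 ketone (tribenzyl ether)
Product: 32 target 1-[3-[(3-butanoyl-2,4-dihydroxy-6-methoxy-5-methylphenyl)methyl]-2,4,6-trihydroxy-5-methylphenyl]pentan-1-one
Conditions: H2 (1 atm), 10% Pd/C, EtOAc–MeOH, rt
Reagents that add atoms: none
Why: catalytic hydrogenolysis removes the three aryl benzyl ethers under neutral conditions, while the hydrogen-bonded aryl ketones, the methyl ether and the diarylmethane should not be reduced at 1 atm and room temperature.

**Compound list**

1 | 2-methylphloroglucinol (2-methylbenzene-1,3,5-triol) | Cc1c(O)cc(O)cc1O | starting material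
2 | pentanoyl chloride | CCCCC(Cl)=O | starting material
3 | 1-(2,4,6-trihydroxy-3-methylphenyl)pentan-1-one | CCCCC(=O)c1c(O)cc(O)c(C)c1O | intermediate
4 | N-[(2,4,6-trihydroxy-3-methyl-5-pentanoylphenyl)methylidene]-N-methylmethanaminium chloride | CCCCC(=O)c1c(O)c(C)c(O)c(C=[N+](C)C)c1O.[Cl-] | intermediate
5 | 2,4,6-trihydroxy-3-methyl-5-pentanoylbenzaldehyde | CCCCC(=O)c1c(O)c(C)c(O)c(C=O)c1O | intermediate
6 | 2,4,6-tris(benzyloxy)-3-methyl-5-pentanoylbenzaldehyde | CCCCC(=O)c1c(OCc2ccccc2)c(C)c(OCc2ccccc2)c(C=O)c1OCc1ccccc1 | intermediate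
7 | 1-[2,4,6-tris(benzyloxy)-3-(hydroxymethyl)-5-methylphenyl]pentan-1-one | CCCCC(=O)c1c(OCc2ccccc2)c(C)c(OCc2ccccc2)c(CO)c1OCc1ccccc1 | intermediate
8 | 1-[2,4,6-tris(benzyloxy)-3-(bromomethyl)-5-methylphenyl]pentan-1-one | CCCCC(=O)c1c(OCc2ccccc2)c(C)c(OCc2ccccc2)c(CBr)c1OCc1ccccc1 | intermediate
9 | trichloroethylene | ClC=C(Cl)Cl | starting material
10 | dichloroacetylene | ClC#CCl | intermediate
11 | (E)-1,2-dichloro-1-methoxyethene | CO/C(Cl)=C\Cl | intermediate
12 | chloro(methoxy)ethyne | COC#CCl | intermediate
13 | lithium methoxyacetylide | [Li]C#COC | intermediate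
14 | bromo(methoxyethynyl)zinc | COC#C[Zn]Br | intermediate
15 | 1-[2,4,6-tris(benzyloxy)-3-(3-methoxyprop-2-yn-1-yl)-5-methylphenyl]pentan-1-one | CCCCC(=O)c1c(OCc2ccccc2)c(C)c(OCc2ccccc2)c(CC#COC)c1OCc1ccccc1 | intermediate
16 | propanoyl chloride | CCC(Cl)=O | starting material
17 | methylketene (prop-1-en-1-one) | CC=C=O | intermediate
18 | racemic 2-{[2,4,6-tris(benzyloxy)-3-methyl-5-pentanoylphenyl]methyl}-3-methoxy-4-methylcyclobut-2-en-1-one | CCCCC(=O)c1c(OCc2ccccc2)c(C)c(OCc2ccccc2)c(CC2=C(OC)C(C)C2=O)c1OCc1ccccc1 | intermediate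
19 | acetylene | C#C | starting material
20 | lithium acetylide | [Li]C#C | intermediate
21 | lithium ethynolate | [Li]OC#C | intermediate
22 | (triisopropylsilyloxy)acetylene | C#CO[Si](C(C)C)(C(C)C)C(C)C | intermediate
23 | vinylketene: 2-{[2,4,6-tris(benzyloxy)-3-methyl-5-pentanoylphenyl]methyl}-3-methoxypenta-1,3-dien-1-one, methyl trans to the ketene-bearing carbon | CCCCC(=O)c1c(OCc2ccccc2)c(C)c(OCc2ccccc2)c(CC(=C=O)/C(OC)=C/C)c1OCc1ccccc1 | intermediate
24 | racemic 4-{[2,4,6-tris(benzyloxy)-3-methyl-5-pentanoylphenyl]methyl}-4-(1-methoxyprop-1-en-1-yl)-3-(triisopropylsilyloxy)cyclobut-2-en-1-one | CCCCC(=O)c1c(OCc2ccccc2)c(C)c(OCc2ccccc2)c(CC2(/C(OC)=C/C)C(O[Si](C(C)C)(C(C)C)C(C)C)=CC2=O)c1OCc1ccccc1 | intermediate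
25 | dienylketene: 4-{[2,4,6-tris(benzyloxy)-3-methyl-5-pentanoylphenyl]methyl}-5-methoxy-3-(triisopropylsilyloxy)hepta-1,3,5-trien-1-one, ketenyl and propenyl groups cis on the central double bond | CCCCC(=O)c1c(OCc2ccccc2)c(C)c(OCc2ccccc2)c(CC(/C(OC)=C/C)=C(/C=C=O)O[Si](C(C)C)(C(C)C)C(C)C)c1OCc1ccccc1 | intermediate
26 | racemic 4-{[2,4,6-tris(benzyloxy)-3-methyl-5-pentanoylphenyl]methyl}-5-methoxy-6-methyl-3-(triisopropylsilyloxy)cyclohexa-2,4-dien-1-one | CCCCC(=O)c1c(OCc2ccccc2)c(C)c(OCc2ccccc2)c(CC2=C(OC)C(C)C(=O)C=C2O[Si](C(C)C)(C(C)C)C(C)C)c1OCc1ccccc1 | intermediate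
27 | 1-[2,4,6-tris(benzyloxy)-3-{[4-hydroxy-2-methoxy-3-methyl-6-(triisopropylsilyloxy)phenyl]methyl}-5-methylphenyl]pentan-1-one | CCCCC(=O)c1c(OCc2ccccc2)c(C)c(OCc2ccccc2)c(Cc2c(O[Si](C(C)C)(C(C)C)C(C)C)cc(O)c(C)c2OC)c1OCc1ccccc1 | intermediate
28 | 1-[2,4,6-tris(benzyloxy)-3-[(4,6-dihydroxy-2-methoxy-3-methylphenyl)methyl]-5-methylphenyl]pentan-1-one | CCCCC(=O)c1c(OCc2ccccc2)c(C)c(OCc2ccccc2)c(Cc2c(O)cc(O)c(C)c2OC)c1OCc1ccccc1 | intermediate
29 | butanenitrile | CCCC#N | starting material
30 | 1-[3-{[2,4,6-tris(benzyloxy)-3-methyl-5-pentanoylphenyl]methyl}-2,6-dihydroxy-4-methoxy-5-methylphenyl]butan-1-iminium chloride | CCCCC(=O)c1c(OCc2ccccc2)c(C)c(OCc2ccccc2)c(Cc2c(O)c(C(=[NH2+])CCC)c(O)c(C)c2OC)c1OCc1ccccc1.[Cl-] | intermediate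
31 | 1-[2,4,6-tris(benzyloxy)-3-[(3-butanoyl-2,4-dihydroxy-6-methoxy-5-methylphenyl)methyl]-5-methylphenyl]pentan-1-one | CCCCC(=O)c1c(OCc2ccccc2)c(C)c(OCc2ccccc2)c(Cc2c(O)c(C(=O)CCC)c(O)c(C)c2OC)c1OCc1ccccc1 | intermediate
32 | 1-[3-[(3-butanoyl-2,4-dihydroxy-6-methoxy-5-methylphenyl)methyl]-2,4,6-trihydroxy-5-methylphenyl]pentan-1-one (CNP0210501.0) | CCCCC(=O)c1c(O)c(C)c(O)c(Cc2c(O)c(C(=O)CCC)c(O)c(C)c2OC)c1O | target

**Step count**

Total steps: 13. Longest linear sequence: 11 steps (1, 2, 3, 4, 5, 7, 8, 10, 11, 12, 13); steps 6 and 9 are side branches that supply 11 and 22.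

**Steps most likely to fail, with fallbacks**

1. Step 9. The monolithium acetylide may disproportionate to the insoluble dilithium salt before it is oxygenated. The unhindered parent ynolate may also be silylated at carbon, or the O-silyl product may undergo a silyl shift, giving (triisopropylsilyl)ketene in place of the siloxyalkyne. The fallback switches to a C-substituted siloxyalkyne, the class for which acetylide oxygenation, O-silylation and the benzannulation are all well established, and which carries the butanoyl carbons at the alcohol oxidation level. It sets out from cyclobutenone 18 and commercial hex-1-yn-3-ol. The alcohol is silylated (t-BuMe2SiCl, imidazole, DMF) to racemic tert-butyl(hex-1-yn-3-yloxy)dimethylsilane F1. Lithiation (n-BuLi), oxygenation with t-BuOOLi and O-silylation with i-Pr3SiOSO2CF3 then give the racemic siloxyalkyne tert-butyldimethyl{[1-(triisopropylsilyloxy)hex-1-yn-3-yl]oxy}silane F2. Heating F2 with 18 (toluene, 80 → 110 °C) should give, by the same benzannulation and with the same regiochemistry, the ring B phenol bearing a silyl-protected 1-hydroxybutyl group at C3', F3. Bu4NF removes both silyl groups to give the triol 1-[2,4,6-tris(benzyloxy)-3-{[2,4-dihydroxy-3-(1-hydroxybutyl)-6-methoxy-5-methylphenyl]methyl}-5-methylphenyl]pentan-1-one F4. MnO2 (CH2Cl2, rt) oxidises the benzylic carbinol of F4 to the ketone, which is compound 31, where the route is rejoined; steps 11 and 12 are then not needed.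

2. Step 10. The 3-methoxy group may slow the electrocyclic opening of 18. The ketene α-carbon, crowded by the ring A benzyl group, may close the four-membered ring with the alkyne too slowly, so that the vinylketene dimerises or acylates the product phenol. The fallback gives up the annulation and joins two preformed rings; it sets out from 1 and 8. Friedel–Crafts butanoylation of 1 (butanoyl chloride, AlCl3, PhNO2) gives 1-(2,4,6-trihydroxy-3-methylphenyl)butan-1-one F5. Methylation with one equivalent of Me2SO4 (K2CO3, acetone) occurs at the only hydroxyl not chelated to the ketone and gives 1-(2,6-dihydroxy-4-methoxy-3-methylphenyl)butan-1-one F6. Friedel–Crafts C-benzylation of the single free ring carbon of F6 with bromide 8 (ZnCl2, CH2Cl2, 0 °C) should give compound 31 directly, where the route is rejoined before the hydrogenolysis.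

3. Step 12. Both rings are phloroglucinol-type, so the acid may protonate an ipso carbon and split the diarylmethane bridge, or strip the benzyl ethers next to the ring A ketone, before C-acylation is complete. The fallback builds the ketone without acid; it sets out from diol 28. Magnesium-mediated ortho-formylation (MgCl2, Et3N, paraformaldehyde, MeCN, reflux) at the one free ring B carbon gives the aldehyde 3-{[2,4,6-tris(benzyloxy)-3-methyl-5-pentanoylphenyl]methyl}-2,6-dihydroxy-4-methoxy-5-methylbenzaldehyde F7. Excess PrMgBr (THF, −40 °C) adds to the chelated aldehyde in preference to the hindered ring A ketone and gives the carbinol F4. MnO2 oxidation of F4 then gives compound 31, where the route is rejoined.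

**Further compounds**

F1 | step 9 | racemic tert-butyl(hex-1-yn-3-yloxy)dimethylsilane | CCCC(O[Si](C)(C)C(C)(C)C)C#C
F2 | step 9 | racemic tert-butyldimethyl{[1-(triisopropylsilyloxy)hex-1-yn-3-yl]oxy}silane | CCCC(O[Si](C)(C)C(C)(C)C)C#CO[Si](C(C)C)(C(C)C)C(C)C
F3 | step 9 | racemic 1-[2,4,6-tris(benzyloxy)-3-{[3-[1-(tert-butyldimethylsilyloxy)butyl]-4-hydroxy-6-methoxy-5-methyl-2-(triisopropylsilyloxy)phenyl]methyl}-5-methylphenyl]pentan-1-one | CCCCC(=O)c1c(OCc2ccccc2)c(C)c(OCc2ccccc2)c(Cc2c(O[Si](C(C)C)(C(C)C)C(C)C)c(C(CCC)O[Si](C)(C)C(C)(C)C)c(O)c(C)c2OC)c1OCc1ccccc1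
F4 | step 9 | racemic 1-[2,4,6-tris(benzyloxy)-3-{[2,4-dihydroxy-3-(1-hydroxybutyl)-6-methoxy-5-methylphenyl]methyl}-5-methylphenyl]pentan-1-one | CCCCC(=O)c1c(OCc2ccccc2)c(C)c(OCc2ccccc2)c(Cc2c(O)c(C(O)CCC)c(O)c(C)c2OC)c1OCc1ccccc1
F5 | step 10 | 1-(2,4,6-trihydroxy-3-methylphenyl)butan-1-one | CCCC(=O)c1c(O)cc(O)c(C)c1O
F6 | step 10 | 1-(2,6-dihydroxy-4-methoxy-3-methylphenyl)butan-1-one | CCCC(=O)c1c(O)cc(OC)c(C)c1O
F7 | step 12 | 3-{[2,4,6-tris(benzyloxy)-3-methyl-5-pentanoylphenyl]methyl}-2,6-dihydroxy-4-methoxy-5-methylbenzaldehyde | CCCCC(=O)c1c(OCc2ccccc2)c(C)c(OCc2ccccc2)c(Cc2c(O)c(C=O)c(O)c(C)c2OC)c1OCc1ccccc1
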